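**Retrosynthetic overview**
- The strategy rests on ring B: a pentasubstituted benzene (chroman C4a, C5 prenyl, C6 propyl arm, C7 H, C8 OH, C8a) fused to the 2,2-dimethyldihydropyran. Both rings are disconnected together to a 2-pyrone (diene C3–C6) whose O3 carries, through CMe2–CH2–CH2, an alkyne bearing the prenyl group.
- Forward, an intramolecular [4+2] of pyrone and alkyne followed by loss of CO2 forms C8a–C4a and C6–C5 and closes the dihydropyran and the benzene ring in one operation; fluoride then frees the three phenols.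
- The pyrone is built on 4-hydroxy-6-methyl-2-pyrone: dianion alkylation at the methyl group with the ring A arylethyl iodide, diazo transfer at C3, rhodium carbenoid O–H insertion of the tertiary enynol, silylation at O4.
- The ring A iodide comes from 4-bromoresorcinol (silylation, zinc enolate arylation, bromination, γ-selective prenylboronate coupling, reduction, iodination); the enynol comes from ethyl pent-4-ynoate, prenyl bromide and MeMgBr.
- Ring order: ring A is present from the start; the dihydropyran and ring B form together in the key step.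

Key step: step 13

Remark: Kazinol D has no stereocentre, so no step needs stereocontrol; TBS = tert-butyldimethylsilyl; the zinc ester enolate solution and the prenylboronic ester are taken as bought.

**Route**

Step 1
Reactants: 1 4-bromoresorcinol
Product: 2 1-bromo-2,4-bis(TBS-oxy)benzene
Conditions: TBSCl (2.4 equiv), imidazole (5 equiv), DMF, rt
Reagents that add atoms: tert-butyldimethylsilyl chloride, CC(C)(C)[Si](C)(C)Cl
Why: Standard silylation of phenols with a silyl chloride and imidazole caps both hydroxyls so that the later organometallic and basic steps meet no acidic proton.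

Step 2
Reactants: 2 1-bromo-2,4-bis(TBS-oxy)benzene; 3 (2-tert-butoxy-2-oxoethyl)zinc chloride
Product: 4 tert-butyl 2-[2,4-bis(TBS-oxy)phenyl]acetate
Conditions: [PdBr(P(t-Bu)3)]2 (1 mol%), THF/Et2O, rt to 50 °C
Reagents that add atoms: none
Why: Palladium-catalysed α-arylation of a Reformatsky-type zinc ester enolate (a Negishi-type coupling) runs under neutral conditions that leave aryl silyl ethers intact, and the tert-butyl ester blocks self-condensation.

Step 3
Reactants: 4 tert-butyl 2-[2,4-bis(TBS-oxy)phenyl]acetate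
Product: 5 tert-butyl 2-[5-bromo-2,4-bis(TBS-oxy)phenyl]acetate
Conditions: NBS (1.05 equiv), MeCN, 0 °C, dark
Reagents that add atoms: N-bromosuccinimide, O=C1CCC(=O)N1Br
Why: Electrophilic aromatic bromination should go to C5, the only ring position that is para to one silyloxy group and ortho to the other without being wedged between the two bulky silyl ethers.

Step 4
Reactants: 5 tert-butyl 2-[5-bromo-2,4-bis(TBS-oxy)phenyl]acetate; 6 prenylboronic acid pinacol ester (4,4,5,5-tetramethyl-2-(3-methylbut-2-en-1-yl)-1,3,2-dioxaborolane)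
Product: 7 tert-butyl 2-[2,4-bis(TBS-oxy)-5-(2-methylbut-3-en-2-yl)phenyl]acetate
Conditions: Pd2(dba)3 (2 mol%), JackiePhos (8 mol%), aq K3PO4 (3 equiv), THF, 40 °C
Reagents that add atoms: none
Why: In this ligand-controlled Suzuki–Miyaura allyl–aryl coupling, SE2′ transmetalation places palladium on the tertiary carbon and the electron-poor biarylphosphine should speed reductive elimination ahead of σ–π–σ isomerisation, so the aryl group ends on the quaternary carbon as the 1,1-dimethylallyl group (γ-selective mode).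

Step 5
Reactants: 7 tert-butyl 2-[2,4-bis(TBS-oxy)-5-(2-methylbut-3-en-2-yl)phenyl]acetate
Product: 8 2-[2,4-bis(TBS-oxy)-5-(2-methylbut-3-en-2-yl)phenyl]ethanol
Conditions: i-Bu2AlH (3 equiv), CH2Cl2, −78 to 0 °C; aq potassium sodium tartrate
Reagents that add atoms: none
Why: Hydride reduction of the ester to the primary alcohol by i-Bu2AlH does not touch aryl silyl ethers or the isolated terminal alkene at low temperature.

Step 6
Reactants: 8 2-[2,4-bis(TBS-oxy)-5-(2-methylbut-3-en-2-yl)phenyl]ethanol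
Product: 9 1-(2-iodoethyl)-2,4-bis(TBS-oxy)-5-(2-methylbut-3-en-2-yl)benzene
Conditions: PPh3, I2, imidazole (premixed), CH2Cl2, 0 °C to rt
Reagents that add atoms: iodine, II
Why: Appel-type iodination (phosphonium activation of the primary alcohol, then SN2 by iodide) under imidazole buffering spares the silyl ethers, and premixing the phosphine with iodine keeps free iodine away from the alkene.

Step 7
Reactants: 9 1-(2-iodoethyl)-2,4-bis(TBS-oxy)-5-(2-methylbut-3-en-2-yl)benzene; 10 4-hydroxy-6-methyl-2-pyrone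
Product: 12 6-{3-[2,4-bis(TBS-oxy)-5-(2-methylbut-3-en-2-yl)phenyl]propyl}-4-hydroxy-2H-pyran-2-one, via dilithium dianion of the pyrone 11 (not isolated)
Conditions: 10 (2 equiv), LiN(i-Pr)2 (4.1 equiv), THF/DMPU, −78 °C; then 9, −78 to 0 °C; 1 M HCl to pH 4
Reagents that add atoms: none
Why: This is the C-alkylation of the dianion of triacetic acid lactone, whose second deprotonation creates a vinylogous carbanion at the 6-methyl group that is far more nucleophilic than the 4-oxido oxygen or C3, so SN2 on the primary iodide builds the three-carbon link while the excess dianion offsets any loss of iodide by elimination.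

Step 8
Reactants: 12 6-{3-[2,4-bis(TBS-oxy)-5-(2-methylbut-3-en-2-yl)phenyl]propyl}-4-hydroxy-2H-pyran-2-one
Product: 13 6-{3-[2,4-bis(TBS-oxy)-5-(2-methylbut-3-en-2-yl)phenyl]propyl}-3-diazo-2H-pyran-2,4(3H)-dione
Conditions: 4-acetamidobenzenesulfonyl azide (1.2 equiv), Et3N (1.5 equiv), MeCN, 0 °C to rt
Reagents that add atoms: 4-acetamidobenzenesulfonyl azide, CC(=O)Nc1ccc(cc1)S(=O)(=O)N=[N+]=[N-]
Why: Regitz diazo transfer from a sulfonyl azide to C3 of the 4-hydroxy-2-pyrone, which reacts as a cyclic 1,3-dicarbonyl compound under mild amine base.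

Step 9
Reactants: 14 ethyl pent-4-ynoate; 15 prenyl bromide (1-bromo-3-methylbut-2-ene)
Product: 16 ethyl 8-methylnon-7-en-4-ynoate
Conditions: CuI (20 mol%), K2CO3 (1.5 equiv), DMF, rt
Reagents that add atoms: none
Why: Formation of the copper acetylide under carbonate base and SN2 substitution at the primary carbon of the allylic bromide should give the skipped enyne, a standard alkyne allylation mediated by monovalent copper that tolerates the ester.

Step 10
Reactants: 16 ethyl 8-methylnon-7-en-4-ynoate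
Product: 17 2,9-dimethyldec-8-en-5-yn-2-ol
Conditions: MeMgBr (3 equiv), THF, 0 °C to rt; aq NH4Cl
Reagents that add atoms: methylmagnesium bromide, C[Mg]Br
Why: Double Grignard addition to the ester gives the tertiary dimethyl carbinol, and the internal alkyne and the trisubstituted alkene are inert to the reagent.

Step 11
Reactants: 13 6-{3-[2,4-bis(TBS-oxy)-5-(2-methylbut-3-en-2-yl)phenyl]propyl}-3-diazo-2H-pyran-2,4(3H)-dione; 17 2,9-dimethyldec-8-en-5-yn-2-ol
Product: 18 6-{3-[2,4-bis(TBS-oxy)-5-(2-methylbut-3-en-2-yl)phenyl]propyl}-3-[(2,9-dimethyldec-8-en-5-yn-2-yl)oxy]-4-hydroxy-2H-pyran-2-one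
Conditions: Rh2(OAc)4 (2 mol%), 17 (3 equiv), ClCH2CH2Cl, 80 °C, slow addition of 13; excess 17 recovered
Reagents that add atoms: none
Why: Dirhodium tetraacetate turns the 2-diazo-1,3-dicarbonyl unit into an electrophilic rhodium carbenoid that is trapped by the hydroxyl oxygen (oxonium ylide then proton shift, a carbenoid O–H insertion), enolisation restores the 4-hydroxy-2-pyrone, and excess alcohol with slow addition of the diazo compound should hold back dimerisation and addition to the π-bonds.

Step 12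
Reactants: 18 6-{3-[2,4-bis(TBS-oxy)-5-(2-methylbut-3-en-2-yl)phenyl]propyl}-3-[(2,9-dimethyldec-8-en-5-yn-2-yl)oxy]-4-hydroxy-2H-pyran-2-one
Product: 19 4-(TBS-oxy)-6-{3-[2,4-bis(TBS-oxy)-5-(2-methylbut-3-en-2-yl)phenyl]propyl}-3-[(2,9-dimethyldec-8-en-5-yn-2-yl)oxy]-2H-pyran-2-one
Conditions: TBSCl (1.3 equiv), imidazole (2.5 equiv), CH2Cl2, 0 °C to rt; non-aqueous work-up, Et3N-deactivated silica
Reagents that add atoms: tert-butyldimethylsilyl chloride, CC(C)(C)[Si](C)(C)Cl
Why: O-silylation of the acidic vinylogous carboxylic acid at O4 should give the 4-silyloxy-2-pyrone, the conjugated silyl tautomer, under conditions too mild to cleave the tertiary ether.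

Step 13
Reactants: 19 4-(TBS-oxy)-6-{3-[2,4-bis(TBS-oxy)-5-(2-methylbut-3-en-2-yl)phenyl]propyl}-3-[(2,9-dimethyldec-8-en-5-yn-2-yl)oxy]-2H-pyran-2-one
Product: 21 tris-TBS ether of Kazinol D (8-(TBS-oxy)-6-{3-[2,4-bis(TBS-oxy)-5-(2-methylbut-3-en-2-yl)phenyl]propyl}-2,2-dimethyl-5-(3-methylbut-2-en-1-yl)chroman), via bridged bicyclic lactone 20 (not isolated)
Conditions: 1,2-Cl2C6H4 (0.005 M, degassed), BHT (10 mol%), 2,6-di-tert-butyl-4-methylpyridine (0.2 equiv), 180 °C, sealed tube
Reagents that add atoms: none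
Why: On heating, the pyrone diene (C3=C4–C5=C6) should add the tethered alkyne in an intramolecular [4+2] cycloaddition to the bridged lactone 20, which loses CO2 by retro-[4+2] cycloreversion and so aromatises to ring B; this is the intramolecular 2-pyrone–alkyne Diels–Alder reaction with CO2 extrusion, a known route to fused benzenes. The dihydropyran closes in the cycloaddition itself as the six-membered ring fixed by the O–CMe2–CH2–CH2 tether (new bond C8a–C4a, from pyrone C3 to the proximal alkyne carbon), and the benzene ring closes by the second new bond (C6–C5, from pyrone C6 to the distal alkyne carbon) followed by the aromatising loss of the lactone bridge. No stereocentre remains in the product, since the two bridgehead centres of 20 vanish with the CO2. The step needs chemoselectivity for the alkyne over the prenyl and 1,1-dimethylallyl alkenes and a single regiochemistry, and both follow from the four-atom tether, which lets only the alkyne span C3 and C6 and only in the orientation that places the prenyl-bearing carbon next to C6. The geminal methyl groups on the tether favour the folded conformer (Thorpe–Ingold effect), and high dilution suppresses intermolecular cycloaddition.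

Step 14
Reactants: 21 tris-TBS ether of Kazinol D
Product: 22 Kazinol D
Conditions: n-Bu4NF (4 equiv), AcOH (4 equiv), THF (degassed), 0 °C to rt
Reagents that add atoms: none
Why: Fluoride cleaves the three aryl silyl ethers by attack at silicon, while acetic acid buffering and exclusion of air protect the electron-rich phenols and leave the alkenes and the chroman ether untouched.

**Compound list**
1 | 4-bromoresorcinol | Oc1ccc(Br)c(O)c1 | starting material
2 | 1-bromo-2,4-bis(TBS-oxy)benzene | CC(C)(C)[Si](C)(C)Oc1ccc(Br)c(O[Si](C)(C)C(C)(C)C)c1 | intermediate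
3 | (2-tert-butoxy-2-oxoethyl)zinc chloride | CC(C)(C)OC(=O)C[Zn]Cl | starting material
4 | tert-butyl 2-[2,4-bis(TBS-oxy)phenyl]acetate | CC(C)(C)OC(=O)Cc1ccc(O[Si](C)(C)C(C)(C)C)cc1O[Si](C)(C)C(C)(C)C | intermediate
5 | tert-butyl 2-[5-bromo-2,4-bis(TBS-oxy)phenyl]acetate | CC(C)(C)OC(=O)Cc1cc(Br)c(O[Si](C)(C)C(C)(C)C)cc1O[Si](C)(C)C(C)(C)C | intermediate
6 | prenylboronic acid pinacol ester | CC(C)=CCB1OC(C)(C)C(C)(C)O1 | starting material
7 | tert-butyl 2-[2,4-bis(TBS-oxy)-5-(2-methylbut-3-en-2-yl)phenyl]acetate | CC(C)(C)OC(=O)Cc1cc(C(C)(C)C=C)c(O[Si](C)(C)C(C)(C)C)cc1O[Si](C)(C)C(C)(C)C | intermediate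
8 | 2-[2,4-bis(TBS-oxy)-5-(2-methylbut-3-en-2-yl)phenyl]ethanol | OCCc1cc(C(C)(C)C=C)c(O[Si](C)(C)C(C)(C)C)cc1O[Si](C)(C)C(C)(C)C | intermediate
9 | 1-(2-iodoethyl)-2,4-bis(TBS-oxy)-5-(2-methylbut-3-en-2-yl)benzene | ICCc1cc(C(C)(C)C=C)c(O[Si](C)(C)C(C)(C)C)cc1O[Si](C)(C)C(C)(C)C | intermediate
10 | 4-hydroxy-6-methyl-2-pyrone | Cc1cc(O)cc(=O)o1 | starting material
11 | dilithium dianion of 4-hydroxy-6-methyl-2-pyrone (4-oxido, 6-methylide) | [Li+].[Li+].[CH2-]c1cc([O-])cc(=O)o1 | intermediate (not isolated)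
12 | 6-{3-[2,4-bis(TBS-oxy)-5-(2-methylbut-3-en-2-yl)phenyl]propyl}-4-hydroxy-2H-pyran-2-one | C=CC(C)(C)c1cc(CCCc2cc(O)cc(=O)o2)c(O[Si](C)(C)C(C)(C)C)cc1O[Si](C)(C)C(C)(C)C | intermediate
13 | 6-{3-[2,4-bis(TBS-oxy)-5-(2-methylbut-3-en-2-yl)phenyl]propyl}-3-diazo-2H-pyran-2,4(3H)-dione | C=CC(C)(C)c1cc(CCCC2=CC(=O)C(=[N+]=[N-])C(=O)O2)c(O[Si](C)(C)C(C)(C)C)cc1O[Si](C)(C)C(C)(C)C | intermediate
14 | ethyl pent-4-ynoate | C#CCCC(=O)OCC | starting material
15 | prenyl bromide | CC(C)=CCBr | starting material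
16 | ethyl 8-methylnon-7-en-4-ynoate | CCOC(=O)CCC#CCC=C(C)C | intermediate
17 | 2,9-dimethyldec-8-en-5-yn-2-ol | CC(C)(O)CCC#CCC=C(C)C | intermediate
18 | 6-{3-[2,4-bis(TBS-oxy)-5-(2-methylbut-3-en-2-yl)phenyl]propyl}-3-[(2,9-dimethyldec-8-en-5-yn-2-yl)oxy]-4-hydroxy-2H-pyran-2-one | C=CC(C)(C)c1cc(CCCc2cc(O)c(OC(C)(C)CCC#CCC=C(C)C)c(=O)o2)c(O[Si](C)(C)C(C)(C)C)cc1O[Si](C)(C)C(C)(C)C | intermediate
19 | 4-O-TBS ether of 18 (key-step precursor) | C=CC(C)(C)c1cc(CCCc2cc(O[Si](C)(C)C(C)(C)C)c(OC(C)(C)CCC#CCC=C(C)C)c(=O)o2)c(O[Si](C)(C)C(C)(C)C)cc1O[Si](C)(C)C(C)(C)C | intermediate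
20 | bridged lactone (2-oxabicyclo[2.2.2]octa-5,7-dien-3-one; lactone bridge between former pyrone C3 and C6, dihydropyran fused at C3 and the former proximal alkyne carbon; racemic, the two bridgeheads fixed relative to each other by the bicycle) | O=C1OC2(CCCc4cc(C(C)(C)C=C)c(O[Si](C)(C)C(C)(C)C)cc4O[Si](C)(C)C(C)(C)C)C=C(O[Si](C)(C)C(C)(C)C)C13OC(C)(C)CCC3=C2CC=C(C)C | intermediate (not isolated)
21 | tris-TBS ether of Kazinol D | C=CC(C)(C)c1cc(CCCc2cc(O[Si](C)(C)C(C)(C)C)c3c(c2CC=C(C)C)CCC(C)(C)O3)c(O[Si](C)(C)C(C)(C)C)cc1O[Si](C)(C)C(C)(C)C | intermediate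
22 | Kazinol D (4-{3-[8-hydroxy-2,2-dimethyl-5-(3-methylbut-2-en-1-yl)chroman-6-yl]propyl}-6-(2-methylbut-3-en-2-yl)benzene-1,3-diol; achiral) | C=CC(C)(C)c1cc(CCCc2cc(O)c3c(c2CC=C(C)C)CCC(C)(C)O3)c(O)cc1O | target

**Step count**
Total: 14 steps. Longest linear sequence: 12 steps (steps 1–8, then 11–14); steps 9 and 10 make the enynol branch.

**Three steps most likely to fail**

1. Step 13. The donor-substituted pyrone may add the unactivated alkyne too slowly, so that thermal elimination of the tertiary alkyl group from O3 or loss of silyl from O4 outruns the cycloaddition. The fallback reverses the electron demand with an acyloxy pyrone. From 18, pivaloyl chloride with Et3N and DMAP in CH2Cl2 should give the 4-pivaloyloxy pyrone F1, a more electron-poor diene without the labile silyl vinylogous ester. Heating F1 as in step 13 should pass through the bridged lactone F2 and give, after loss of CO2, the aryl pivalate F3. i-Bu2AlH in CH2Cl2 at −78 °C then frees the ring B phenol as the bis-silyl ether F4, and n-Bu4NF/AcOH as in step 14 gives 22.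

2. Step 11. The carbenoid may add to the alkyne or alkenes of 17 (furan or cyclopropane formation) or dimerise, because insertion into the hindered tertiary hydroxyl is slow. The fallback makes the ether by Williamson alkylation and builds the pyrone ring around it. From 17, NaH and bromoacetic acid in THF at reflux should give the alkoxyacetic acid F5, and MeI/K2CO3 its methyl ester F6. LiN(i-Pr)2 followed by N-acetylimidazole (crossed Claisen condensation) gives the 2-alkoxyacetoacetate F7, whose dianion is acylated with N-methoxy-N-methylacetamide to the 2-alkoxy-3,5-dioxohexanoate F8. DBU in toluene at reflux lactonises F8 to the 3-alkoxy-4-hydroxy-6-methyl-2-pyrone F9. Its dilithium dianion F10 is alkylated with 9 under the conditions of step 7, which rejoins the route at 18.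

3. Step 4. Isomerisation of the σ-allylpalladium to its primary terminus before reductive elimination would give the linear prenyl arene, and the ortho silyloxy group may slow the coupling or be cleaved by the aqueous phosphate. The fallback delivers the 1,1-dimethylallyl group by an aromatic Claisen rearrangement. From 1, prenyl bromide 15 and K2CO3 in acetone should alkylate the less hindered hydroxyl para to bromine to give 2-bromo-5-(3-methylbut-2-enyloxy)phenol F11, and TBSCl/imidazole gives its silyl ether F12. Arylation of (2-ethoxy-2-oxoethyl)zinc bromide with F12 under the catalyst of step 2 gives the ethyl arylacetate F13. Heating F13 in N,N-diethylaniline at 180 °C should move the prenyl group from O4 to C5 with allylic inversion ([3,3] shift to the ortho position not flanked by the silyloxy group), giving the phenol F14. TBSOTf/2,6-lutidine gives the bis-silyl ethyl ester F15, and i-Bu2AlH reduction as in step 5 gives 8, where the route is rejoined.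

**Further compounds**
F1 | step 13 | 4-pivaloyloxy analogue of 19 (pivalate of 18) | C=CC(C)(C)c1cc(CCCc2cc(OC(=O)C(C)(C)C)c(OC(C)(C)CCC#CCC=C(C)C)c(=O)o2)c(O[Si](C)(C)C(C)(C)C)cc1O[Si](C)(C)C(C)(C)C
F2 | step 13 | bridged lactone from F1 (racemic, not isolated) | O=C1OC2(CCCc4cc(C(C)(C)C=C)c(O[Si](C)(C)C(C)(C)C)cc4O[Si](C)(C)C(C)(C)C)C=C(OC(=O)C(C)(C)C)C13OC(C)(C)CCC3=C2CC=C(C)C
F3 | step 13 | 8-O-pivaloyl bis-TBS Kazinol D | C=CC(C)(C)c1cc(CCCc2cc(OC(=O)C(C)(C)C)c3c(c2CC=C(C)C)CCC(C)(C)O3)c(O[Si](C)(C)C(C)(C)C)cc1O[Si](C)(C)C(C)(C)C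
F4 | step 13 | ring A bis-TBS ether of Kazinol D | C=CC(C)(C)c1cc(CCCc2cc(O)c3c(c2CC=C(C)C)CCC(C)(C)O3)c(O[Si](C)(C)C(C)(C)C)cc1O[Si](C)(C)C(C)(C)C
F5 | step 11 | 2-[(2,9-dimethyldec-8-en-5-yn-2-yl)oxy]acetic acid | OC(=O)COC(C)(C)CCC#CCC=C(C)C
F6 | step 11 | methyl 2-[(2,9-dimethyldec-8-en-5-yn-2-yl)oxy]acetate | COC(=O)COC(C)(C)CCC#CCC=C(C)C
F7 | step 11 | methyl 2-[(2,9-dimethyldec-8-en-5-yn-2-yl)oxy]-3-oxobutanoate | COC(=O)C(OC(C)(C)CCC#CCC=C(C)C)C(C)=O
F8 | step 11 | methyl 2-[(2,9-dimethyldec-8-en-5-yn-2-yl)oxy]-3,5-dioxohexanoate | COC(=O)C(OC(C)(C)CCC#CCC=C(C)C)C(=O)CC(C)=O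
F9 | step 11 | 3-[(2,9-dimethyldec-8-en-5-yn-2-yl)oxy]-4-hydroxy-6-methyl-2H-pyran-2-one | Cc1cc(O)c(OC(C)(C)CCC#CCC=C(C)C)c(=O)o1
F10 | step 11 | dilithium dianion of F9 (not isolated) | [Li+].[Li+].[CH2-]c1cc([O-])c(OC(C)(C)CCC#CCC=C(C)C)c(=O)o1
F11 | step 4 | 2-bromo-5-(3-methylbut-2-enyloxy)phenol | Oc1cc(OCC=C(C)C)ccc1Br
F12 | step 4 | 1-bromo-2-(TBS-oxy)-4-(3-methylbut-2-enyloxy)benzene | CC(C)(C)[Si](C)(C)Oc1cc(OCC=C(C)C)ccc1Br
F13 | step 4 | ethyl 2-[2-(TBS-oxy)-4-(3-methylbut-2-enyloxy)phenyl]acetate | CCOC(=O)Cc1ccc(OCC=C(C)C)cc1O[Si](C)(C)C(C)(C)C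
F14 | step 4 | ethyl 2-[2-(TBS-oxy)-4-hydroxy-5-(2-methylbut-3-en-2-yl)phenyl]acetate | CCOC(=O)Cc1cc(C(C)(C)C=C)c(O)cc1O[Si](C)(C)C(C)(C)C
F15 | step 4 | ethyl 2-[2,4-bis(TBS-oxy)-5-(2-methylbut-3-en-2-yl)phenyl]acetate | CCOC(=O)Cc1cc(C(C)(C)C=C)c(O[Si](C)(C)C(C)(C)C)cc1O[Si](C)(C)C(C)(C)C
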